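**Retrosynthetic overview** (halimane numbering: ring A = C1–C5, C10; ring B = C5–C10; C17 on C8, C18 = carboxyl on C4, C20 on C9)
1. The 13-hydroxy-14,15-diacetate is traced back to the 13E allylic alcohol by Sharpless epoxidation, invertive hydrolysis at C13 and acetylation.
2. The C1=C10 alkene and the C5–H are unmasked from a Δ5(10)-octalin bearing an α-hydroxyl at C1 by reductive 1,3-transposition through an allylic diazene; the same operation turns C17–OH into the C8 methyl.
3. Key disconnection: ring B by Diels–Alder addition of acrolein (C7=C8, carbonyl carbon = C17) to the bis-exocyclic diene C6=C5–C10=C9 on ring A, forming C6–C7 and C8–C9. The enabling feature is that ring B is a six-membered ring in which a two-carbon unit (C7–C8, with C17 on C8 cis to the C9 methyl) bridges C6 and the quaternary C9, both attached to the C5–C10 pair next to the C1=C10 alkene, so ring B is a cyclohexene retron after alkene transposition.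
4. The diene comes from Pd-catalysed 6-exo-dig carbopalladation of an enol triflate onto a propynyl carbinol, terminated by B-alkyl Suzuki coupling with the side-chain borane; C4 is set by an organocatalytic Michael addition and C1 by an asymmetric alkynylation.
5. Ring order: ring A (step 7), then ring B (step 9); the side-chain epoxide (step 13) is transient.

Key step: step 9

Assumption: in steps 1 and 2 the catalyst and ligand antipodes are those that give the descriptors drawn; both steps are under reagent control.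

Step 1
Reactants: 1 tert-butyl 2-methyl-3-oxobutanoate; 2 acrolein
Product: 3 tert-butyl (2S)-2-acetyl-2-methyl-5-oxopentanoate
Conditions: 6'-hydroxy cinchona alkaloid catalyst with a 9-O-phenanthryl group (10 mol %), CH2Cl2, −24 °C
Reagents that add atoms: none
Why: An organocatalytic asymmetric Michael addition of the α-substituted β-keto ester to acrolein should create the quaternary C4 centre by face-selective attack of the hydrogen-bonded enol, the bulky tert-butyl ester helping selectivity.

Step 2
Reactants: 3 tert-butyl (2S)-2-acetyl-2-methyl-5-oxopentanoate; 4 propyne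
Product: 5 tert-butyl (2S,5S)-2-acetyl-5-hydroxy-2-methyloct-6-ynoate
Conditions: ZnEt2 (2 equiv), BINOL (40 mol %), Ti(OiPr)4 (25 mol %), CH2Cl2/toluene, rt; aq. NH4Cl
Reagents that add atoms: none
Why: A BINOL–titanium-catalysed asymmetric alkynylzinc addition to the aldehyde should set the C1 carbinol under ligand control, independent of the remote C4 centre, while the hindered methyl ketone and the ester are left alone.

Step 3
Reactants: 5 tert-butyl (2S,5S)-2-acetyl-5-hydroxy-2-methyloct-6-ynoate
Product: 6 tert-butyl (2S,5S)-2-acetyl-2-methyl-5-(triethylsilyloxy)oct-6-ynoate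
Conditions: Et3SiCl, imidazole, CH2Cl2, 0 °C
Reagents that add atoms: chlorotriethylsilane, CC[Si](Cl)(CC)CC
Why: Standard silylation protects the propargylic alcohol against the base and triflating agent of step 4 without touching a stereocentre.

Step 4
Reactants: 6 tert-butyl (2S,5S)-2-acetyl-2-methyl-5-(triethylsilyloxy)oct-6-ynoate
Product: 7 tert-butyl (2S,5S)-2-methyl-5-(triethylsilyloxy)-2-[1-(trifluoromethylsulfonyloxy)ethenyl]oct-6-ynoate
Conditions: KN(SiMe3)2, THF, −78 °C; then PhNTf2, −78 → 0 °C
Reagents that add atoms: N-phenylbis(trifluoromethanesulfonimide), O=S(=O)(N(c1ccccc1)S(=O)(=O)C(F)(F)F)C(F)(F)F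
Why: Enolate O-triflation is regiospecific because only the methyl group of the ketone can be deprotonated (C4 is quaternary and the ester has no α-hydrogen).

Step 5
Reactants: 8 (2E)-3-methylpent-2-en-4-yn-1-ol
Product: 9 tert-butyl{[(2E)-3-methylpent-2-en-4-yn-1-yl]oxy}diphenylsilane
Conditions: tBuPh2SiCl, imidazole, CH2Cl2, rt
Reagents that add atoms: tert-butyl(chloro)diphenylsilane, CC(C)(C)[Si](Cl)(c1ccccc1)c1ccccc1
Why: Silylation of the primary allylic alcohol gives an ether that should survive every step up to step 12.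

Step 6
Reactants: 9 tert-butyl{[(2E)-3-methylpent-2-en-4-yn-1-yl]oxy}diphenylsilane
Product: 10 tert-butyl{[(2E)-3-methylpenta-2,4-dien-1-yl]oxy}diphenylsilane
Conditions: H2 (1 atm), Pd/CaCO3 poisoned with Pb(OAc)2, quinoline, hexane/EtOAc, rt
Reagents that add atoms: none
Why: Semi-hydrogenation of the terminal alkyne over poisoned palladium should stop at the vinyl group and leave the E-trisubstituted alkene unchanged.

Step 7
Reactants: 7 enol triflate from step 4; 10 tert-butyl{[(2E)-3-methylpenta-2,4-dien-1-yl]oxy}diphenylsilane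
Product: 12 tert-butyl (1S,3E,4S)-3-[(5E)-7-(tert-butyldiphenylsilyloxy)-5-methylhept-5-en-2-ylidene]-1-methyl-2-methylidene-4-(triethylsilyloxy)cyclohexane-1-carboxylate, via B-alkyl-9-BBN 11 (not isolated)
Conditions: 10, 9-BBN, THF, 0 °C → rt; then 7, PdCl2(dppf) (5 mol %), AsPh3 (10 mol %), Cs2CO3, DMF/THF/H2O, 50 °C
Reagents that add atoms: none
Why: Anti-Markovnikov hydroboration of the vinyl group is followed by a cyclic carbopalladation–Suzuki–Miyaura cascade, in which oxidative addition of the triflate to zerovalent palladium, 6-exo-dig syn-carbopalladation of the alkyne (closing ring A) and B-alkyl coupling place the side chain cis to C5 and the C20 methyl cis to C1, so the syn addition fixes the tetrasubstituted alkene geometry.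

Step 8
Reactants: 12 ring A diene triethylsilyl ether
Product: 13 tert-butyl (1S,3E,4S)-3-[(5E)-7-(tert-butyldiphenylsilyloxy)-5-methylhept-5-en-2-ylidene]-4-hydroxy-1-methyl-2-methylidenecyclohexane-1-carboxylate
Conditions: HF·pyridine, excess pyridine, THF, 0 °C
Reagents that add atoms: none
Why: Buffered fluoride desilylation should cleave the secondary triethylsilyl ether selectively over the primary tert-butyldiphenylsilyl ether, freeing the C1 hydroxyl that serves as the tether handle.

Step 9
Reactants: 13 dienol from step 8; 2 acrolein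
Product: 15 tert-butyl (1S,4S,5S,6R)-5-[(3E)-5-(tert-butyldiphenylsilyloxy)-3-methylpent-3-en-1-yl]-6-formyl-4-hydroxy-1,5-dimethyl-1,2,3,4,5,6,7,8-octahydronaphthalene-1-carboxylate, via bromomagnesium alkoxide 14 (not isolated)
Conditions: MgBr2·OEt2 (1.5 equiv), Et3N (1.6 equiv), CH2Cl2, 0 °C; then acrolein (3 equiv), −20 → 0 °C; aq. NH4Cl
Reagents that add atoms: none
Why: Deprotonation of the C1 hydroxyl in the presence of MgBr2 gives alkoxide 14, whose divalent magnesium binds and activates the acrolein carbonyl, so that a concerted, asynchronous [4+2] cycloaddition inside an eight-membered chelate joins C7 to C6 and C8 to C9 of the s-cis-locked C6=C5–C10=C9 diene. The closest known reaction type is the hydroxyl-directed, magnesium-tethered Diels–Alder reaction of dienols whose carbinol carbon sits on an inner diene carbon with enals and acrylates. Ring B closes as a six-membered carbocycle by suprafacial addition to both diene termini through a boat-like endo transition state, and because the chelate is large no bridgehead alkene is demanded. The quaternary centre C9 is set by the E geometry of C9=C10 (methyl outside, side chain inside, fixed in step 7) together with attack on the diene face that bears the axial C1 oxygen, and C8 is set by the endo orientation of the formyl group that the chelate enforces, which places C17 cis to the C9 methyl. The step needs regioselectivity (C8, not C7, bonding to C9), which the tether, the larger HOMO coefficient at C6 and the LUMO coefficient at the acrolein β-carbon all favour, and facial selectivity, for which the axial C1 oxygen (A(1,3) strain with the C9 methyl) and the axial C4 ester on the opposite face act in the same sense. The trisubstituted side-chain alkene should not compete as diene or dienophile, and the low temperature should suppress 1,5-hydrogen shift in the Z-substituted diene.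

Step 10
Reactants: 15 hydroxy aldehyde from step 9
Product: 16 tert-butyl (1S,4S,5S,6R)-5-[(3E)-5-(tert-butyldiphenylsilyloxy)-3-methylpent-3-en-1-yl]-4-hydroxy-6-(hydroxymethyl)-1,5-dimethyl-1,2,3,4,5,6,7,8-octahydronaphthalene-1-carboxylate
Conditions: NaBH4, MeOH, 0 °C
Reagents that add atoms: none
Why: Chemoselective borohydride reduction of the aldehyde should leave the hindered tert-butyl ester and all stereocentres untouched.

Step 11
Reactants: 16 diol from step 10
Product: 19 tert-butyl (1S,5S,6R,8aS)-5-[(3E)-5-(tert-butyldiphenylsilyloxy)-3-methylpent-3-en-1-yl]-1,5,6-trimethyl-1,2,3,5,6,7,8,8a-octahydronaphthalene-1-carboxylate, via bis(sulfonylhydrazine) 17 (not isolated), via bis(diazene) 18 (not isolated)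
Conditions: o-nitrobenzenesulfonylhydrazide (5 equiv), PPh3 (5 equiv), diethyl azodicarboxylate (5 equiv), THF, −30 °C; then 23 °C
Reagents that add atoms: none
Why: A double Mitsunobu displacement followed by loss of sulfinic acid gives two monoalkyl diazenes, of which the primary one at C17 loses N2 to leave the C8 methyl, while the allylic one, formed with inversion on the β face of C1, undergoes a suprafacial retro-ene hydrogen shift that delivers hydrogen to the β face of C5 and moves the alkene to C1=C10 (reductive 1,3-transposition), so the C1 stereocentre is traded for C5.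

Step 12
Reactants: 19 silyl ether from step 11
Product: 20 tert-butyl (1S,5S,6R,8aS)-5-[(3E)-5-hydroxy-3-methylpent-3-en-1-yl]-1,5,6-trimethyl-1,2,3,5,6,7,8,8a-octahydronaphthalene-1-carboxylate
Conditions: Bu4NF, THF, 0 °C → rt; aq. NH4Cl
Reagents that add atoms: none
Why: Fluoride desilylation frees the primary allylic alcohol; the tert-butyl ester and both alkenes are inert.

Step 13
Reactants: 20 allylic alcohol from step 12
Product: 21 tert-butyl (1S,5S,6R,8aS)-5-{2-[(2S,3S)-3-(hydroxymethyl)-2-methyloxiran-2-yl]ethyl}-1,5,6-trimethyl-1,2,3,5,6,7,8,8a-octahydronaphthalene-1-carboxylate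
Conditions: Ti(OiPr)4 (10 mol %), L-(+)-diethyl tartrate (12 mol %), tBuOOH, 4 Å molecular sieves, CH2Cl2, −20 °C
Reagents that add atoms: tert-butyl hydroperoxide, CC(C)(C)OO
Why: Sharpless asymmetric epoxidation acts only on the alkene bearing the allylic hydroxyl and, by analogy with geraniol and the L-(+)-tartrate, should give the (13S,14S)-epoxide under reagent control.

Step 14
Reactants: 21 epoxy alcohol from step 13
Product: 22 tert-butyl (1S,5S,6R,8aS)-5-[(3R,4S)-3,4,5-trihydroxy-3-methylpentyl]-1,5,6-trimethyl-1,2,3,5,6,7,8,8a-octahydronaphthalene-1-carboxylate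
Conditions: HClO4 (5 mol %), THF/H2O 3:1, 0 °C
Reagents that add atoms: water, O
Why: Acid-catalysed epoxide hydrolysis should open the 2,3-epoxy alcohol at the tertiary carbon C13 with inversion (C14 is deactivated by the adjacent CH2OH), giving the anti diol with 13R,14S configuration.

Step 15
Reactants: 22 triol ester from step 14
Product: 24 (1S,5S,6R,8aS)-5-[(3R,4S)-3,4,5-trihydroxy-3-methylpentyl]-1,5,6-trimethyl-1,2,3,5,6,7,8,8a-octahydronaphthalene-1-carboxylic acid, via persilylated ester 23 (not isolated)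
Conditions: Me3SiOTf (6 equiv), 2,6-lutidine (8 equiv), CH2Cl2, 0 °C; then aq. citric acid/MeOH, rt
Reagents that add atoms: none
Why: Silyl triflate-mediated tert-butyl ester cleavage (O-silylation, loss of isobutene) under buffered non-protic conditions should avoid protonation of the C1=C10 alkene and ionisation of the tertiary alcohol, and the silyl ester and silyl ethers are hydrolysed on mild acidic work-up.

Step 16
Reactants: 24 triol acid from step 15
Product: 25 (1S,5S,6R,8aS)-5-[(3R,4S)-4,5-diacetoxy-3-hydroxy-3-methylpentyl]-1,5,6-trimethyl-1,2,3,5,6,7,8,8a-octahydronaphthalene-1-carboxylic acid (target)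
Conditions: Ac2O (2.5 equiv), pyridine, 0 °C → rt; aq. NaHCO3, then acidification to pH 3
Reagents that add atoms: acetic anhydride, CC(=O)OC(C)=O
Why: Acetylation in pyridine without a nucleophilic catalyst should acylate the primary and secondary hydroxyls but not the hindered tertiary C13 hydroxyl, and any mixed anhydride at the carboxyl group is hydrolysed on aqueous work-up.

**Compound list**
1 | tert-butyl 2-methyl-3-oxobutanoate | CC(=O)C(C)C(=O)OC(C)(C)C | starting material
2 | acrolein | C=CC=O | starting material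
3 | tert-butyl (2S)-2-acetyl-2-methyl-5-oxopentanoate | CC(=O)[C@](C)(CCC=O)C(=O)OC(C)(C)C | intermediate
4 | propyne | CC#C | starting material
5 | tert-butyl (2S,5S)-2-acetyl-5-hydroxy-2-methyloct-6-ynoate | CC(=O)[C@](C)(CC[C@H](O)C#CC)C(=O)OC(C)(C)C | intermediate
6 | tert-butyl (2S,5S)-2-acetyl-2-methyl-5-(triethylsilyloxy)oct-6-ynoate | CC(=O)[C@](C)(CC[C@H](O[Si](CC)(CC)CC)C#CC)C(=O)OC(C)(C)C | intermediate
7 | tert-butyl (2S,5S)-2-methyl-5-(triethylsilyloxy)-2-[1-(trifluoromethylsulfonyloxy)ethenyl]oct-6-ynoate | C=C(OS(=O)(=O)C(F)(F)F)[C@@](C)(C(=O)OC(C)(C)C)CC[C@H](O[Si](CC)(CC)CC)C#CC | intermediate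
8 | (2E)-3-methylpent-2-en-4-yn-1-ol | C#C/C(C)=C/CO | starting material
9 | tert-butyl{[(2E)-3-methylpent-2-en-4-yn-1-yl]oxy}diphenylsilane | C#C/C(C)=C/CO[Si](c1ccccc1)(c1ccccc1)C(C)(C)C | intermediate
10 | tert-butyl{[(2E)-3-methylpenta-2,4-dien-1-yl]oxy}diphenylsilane | C=C/C(C)=C/CO[Si](c1ccccc1)(c1ccccc1)C(C)(C)C | intermediate
11 | 9-[(3E)-5-(tert-butyldiphenylsilyloxy)-3-methylpent-3-en-1-yl]-9-borabicyclo[3.3.1]nonane | CC(C)(C)[Si](c1ccccc1)(c1ccccc1)OC/C=C(\C)CCB1C2CCCC1CCC2 | intermediate (not isolated)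
12 | tert-butyl (1S,3E,4S)-3-[(5E)-7-(tert-butyldiphenylsilyloxy)-5-methylhept-5-en-2-ylidene]-1-methyl-2-methylidene-4-(triethylsilyloxy)cyclohexane-1-carboxylate | C=C1[C@@](C)(C(=O)OC(C)(C)C)CC[C@H](O[Si](CC)(CC)CC)/C1=C(\C)CC/C(C)=C/CO[Si](c1ccccc1)(c1ccccc1)C(C)(C)C | intermediate
13 | tert-butyl (1S,3E,4S)-3-[(5E)-7-(tert-butyldiphenylsilyloxy)-5-methylhept-5-en-2-ylidene]-4-hydroxy-1-methyl-2-methylidenecyclohexane-1-carboxylate | C=C1[C@@](C)(C(=O)OC(C)(C)C)CC[C@H](O)/C1=C(\C)CC/C(C)=C/CO[Si](c1ccccc1)(c1ccccc1)C(C)(C)C | intermediate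
14 | bromomagnesium alkoxide of 13 | C=C1[C@@](C)(C(=O)OC(C)(C)C)CC[C@H](O[Mg]Br)/C1=C(\C)CC/C(C)=C/CO[Si](c1ccccc1)(c1ccccc1)C(C)(C)C | intermediate (not isolated)
15 | tert-butyl (1S,4S,5S,6R)-5-[(3E)-5-(tert-butyldiphenylsilyloxy)-3-methylpent-3-en-1-yl]-6-formyl-4-hydroxy-1,5-dimethyl-1,2,3,4,5,6,7,8-octahydronaphthalene-1-carboxylate | CC(C)(C)[Si](c1ccccc1)(c1ccccc1)OC/C=C(\C)CC[C@]1(C)C2=C(CC[C@H]1C=O)[C@@](C)(C(=O)OC(C)(C)C)CC[C@@H]2O | intermediate
16 | tert-butyl (1S,4S,5S,6R)-5-[(3E)-5-(tert-butyldiphenylsilyloxy)-3-methylpent-3-en-1-yl]-4-hydroxy-6-(hydroxymethyl)-1,5-dimethyl-1,2,3,4,5,6,7,8-octahydronaphthalene-1-carboxylate | CC(C)(C)[Si](c1ccccc1)(c1ccccc1)OC/C=C(\C)CC[C@]1(C)C2=C(CC[C@H]1CO)[C@@](C)(C(=O)OC(C)(C)C)CC[C@@H]2O | intermediate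
17 | bis[N-amino-N-(2-nitrophenylsulfonyl)amino] derivative of 16 (C17 and inverted C1) | CC(C)(C)[Si](c1ccccc1)(c1ccccc1)OC/C=C(\C)CC[C@]1(C)C2=C(CC[C@H]1CN(N)S(=O)(=O)c1ccccc1[N+](=O)[O-])[C@@](C)(C(=O)OC(C)(C)C)CC[C@H]2N(N)S(=O)(=O)c1ccccc1[N+](=O)[O-] | intermediate (not isolated)
18 | bis(diazene) at C17 and C1 | CC(C)(C)[Si](c1ccccc1)(c1ccccc1)OC/C=C(\C)CC[C@]1(C)C2=C(CC[C@H]1CN=N)[C@@](C)(C(=O)OC(C)(C)C)CC[C@H]2N=N | intermediate (not isolated)
19 | tert-butyl (1S,5S,6R,8aS)-5-[(3E)-5-(tert-butyldiphenylsilyloxy)-3-methylpent-3-en-1-yl]-1,5,6-trimethyl-1,2,3,5,6,7,8,8a-octahydronaphthalene-1-carboxylate | CC(C)(C)[Si](c1ccccc1)(c1ccccc1)OC/C=C(\C)CC[C@]1(C)C2=CCC[C@](C)(C(=O)OC(C)(C)C)[C@H]2CC[C@H]1C | intermediate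
20 | tert-butyl (1S,5S,6R,8aS)-5-[(3E)-5-hydroxy-3-methylpent-3-en-1-yl]-1,5,6-trimethyl-1,2,3,5,6,7,8,8a-octahydronaphthalene-1-carboxylate | OC/C=C(\C)CC[C@]1(C)C2=CCC[C@](C)(C(=O)OC(C)(C)C)[C@H]2CC[C@H]1C | intermediate
21 | tert-butyl (1S,5S,6R,8aS)-5-{2-[(2S,3S)-3-(hydroxymethyl)-2-methyloxiran-2-yl]ethyl}-1,5,6-trimethyl-1,2,3,5,6,7,8,8a-octahydronaphthalene-1-carboxylate | OC[C@@H]3O[C@@]3(C)CC[C@]1(C)C2=CCC[C@](C)(C(=O)OC(C)(C)C)[C@H]2CC[C@H]1C | intermediate
22 | tert-butyl (1S,5S,6R,8aS)-5-[(3R,4S)-3,4,5-trihydroxy-3-methylpentyl]-1,5,6-trimethyl-1,2,3,5,6,7,8,8a-octahydronaphthalene-1-carboxylate | OC[C@H](O)[C@](C)(O)CC[C@]1(C)C2=CCC[C@](C)(C(=O)OC(C)(C)C)[C@H]2CC[C@H]1C | intermediate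
23 | trimethylsilyl ester tris(trimethylsilyl ether) of 24 | C[Si](C)(C)OC[C@H](O[Si](C)(C)C)[C@](C)(O[Si](C)(C)C)CC[C@]1(C)C2=CCC[C@](C)(C(=O)O[Si](C)(C)C)[C@H]2CC[C@H]1C | intermediate (not isolated)
24 | (1S,5S,6R,8aS)-5-[(3R,4S)-3,4,5-trihydroxy-3-methylpentyl]-1,5,6-trimethyl-1,2,3,5,6,7,8,8a-octahydronaphthalene-1-carboxylic acid | OC[C@H](O)[C@](C)(O)CC[C@]1(C)C2=CCC[C@](C)(C(=O)O)[C@H]2CC[C@H]1C | intermediate
25 | (1S,5S,6R,8aS)-5-[(3R,4S)-4,5-diacetoxy-3-hydroxy-3-methylpentyl]-1,5,6-trimethyl-1,2,3,5,6,7,8,8a-octahydronaphthalene-1-carboxylic acid | CC(=O)OC[C@H](OC(C)=O)[C@](C)(O)CC[C@]1(C)C2=CCC[C@](C)(C(=O)O)[C@H]2CC[C@H]1C | target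

**Step count and risks**
Total step count: 16. Longest linear sequence: 14 steps (steps 1–4 and 7–16).

Steps most likely to fail:

Step 9 (Diels–Alder). The tetrasubstituted, twisted C9 terminus may react too slowly, acrolein may add outside the magnesium chelate and erode facial and endo control, or the alkoxide may add to acrolein in an oxa-Michael reaction. The fallback replaces the chelate by a covalent silicon tether and sets out from 13. Silylation with Ph2SiCl2/Et3N followed by allyl alcohol should give the mixed allyl diphenylsilyl ketal F1. Heating in toluene (about 160 °C, radical inhibitor) should effect an intramolecular Diels–Alder reaction that delivers the allyl alkene across C6 and C9 from the face of the C1 oxygen and gives the bridged cyclic diphenylsilylene ketal F2, in which C17 is already a CH2O group. HF·pyridine then cleaves the silylene and the route is rejoined at diol 16.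

Step 7 (cyclisation–coupling cascade). The vinyl triflate may couple directly with the alkylborane before the 6-exo-dig carbopalladation, or the borane may be lost by protodeboronation. The fallback separates ring closure from sp2–sp3 coupling and sets out from 7. Cyclisation with Me3SnSnMe3, Pd(PPh3)4 and LiCl should give the ring A alkenyl(trimethyl)stannane F3 with tin cis to C5. Iododestannylation (I2, CH2Cl2, 0 °C) with retention gives the alkenyl iodide F4. A conventional B-alkyl Suzuki–Miyaura coupling of F4 with borane 11 (PdCl2(dppf), AsPh3, Cs2CO3) rejoins the route at 12.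

Step 11 (double diazene deoxygenation and transposition). Mitsunobu displacement may be incomplete at the hindered secondary allylic C1 or at the β-branched C17, elimination to a triene may compete, and stereospecificity would be lost if C1 ionises. The fallback sets out from 16. Selective tosylation of the primary hydroxyl (TsCl, pyridine, 0 °C) gives the C17 monotosylate F5. LiBHEt3 (THF, 0 °C) reduces it to the C17-methyl allylic alcohol F6. Formylation (formic acetic anhydride, pyridine) gives the C1 allylic formate F7. Decarboxylative hydrogenolysis with Pd(OAc)2/PBu3 in dioxane at 80 °C follows, in which zerovalent palladium ionises anti to the α-formate and hydride is delivered from palladium to the more substituted terminus C5 on the β face. The route is rejoined at 19.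

**Further compounds**
F1 | step 9 | mixed allyl diphenylsilyl ketal of dienol 13 | C=C1[C@@](C)(C(=O)OC(C)(C)C)CC[C@H](O[Si](c2ccccc2)(c2ccccc2)OCC=C)/C1=C(\C)CC/C(C)=C/CO[Si](c1ccccc1)(c1ccccc1)C(C)(C)C
F2 | step 9 | bridged cyclic diphenylsilylene ketal of diol 16 (C1–O–SiPh2–O–C17) | CC(C)(C)[Si](c1ccccc1)(c1ccccc1)OC/C=C(\C)CC[C@]1(C)C2=C(CC[C@H]1CO[Si]3(c4ccccc4)c4ccccc4)[C@@](C)(C(=O)OC(C)(C)C)CC[C@@H]2O3
F3 | step 7 | ring A diene with trimethylstannyl on C9 cis to C5 | C=C1[C@@](C)(C(=O)OC(C)(C)C)CC[C@H](O[Si](CC)(CC)CC)/C1=C(\C)[Sn](C)(C)C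
F4 | step 7 | ring A diene with iodine on C9 cis to C5 | C=C1[C@@](C)(C(=O)OC(C)(C)C)CC[C@H](O[Si](CC)(CC)CC)/C1=C(\C)I
F5 | step 11 | C17 mono-p-toluenesulfonate of diol 16 | CC(C)(C)[Si](c1ccccc1)(c1ccccc1)OC/C=C(\C)CC[C@]1(C)C2=C(CC[C@H]1COS(=O)(=O)c1ccc(C)cc1)[C@@](C)(C(=O)OC(C)(C)C)CC[C@@H]2O
F6 | step 11 | C17-methyl Δ5(10) allylic alcohol (C1 α-hydroxyl) | CC(C)(C)[Si](c1ccccc1)(c1ccccc1)OC/C=C(\C)CC[C@]1(C)C2=C(CC[C@H]1C)[C@@](C)(C(=O)OC(C)(C)C)CC[C@@H]2O
F7 | step 11 | C1 formate of F6 | CC(C)(C)[Si](c1ccccc1)(c1ccccc1)OC/C=C(\C)CC[C@]1(C)C2=C(CC[C@H]1C)[C@@](C)(C(=O)OC(C)(C)C)CC[C@@H]2OC=O
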